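**Retrosynthetic overview**

1. The target is the 3-O-[(2S)-2-methylbutanoate] of (2R,3R)-pinobanksin; the last operation only frees the 5- and 7-hydroxyls from benzyl ethers.
2. The key disconnection is C4–C4a of the pyranone (ring C), made by intramolecular Friedel–Crafts acylation of a 3-aryloxy-2-acyloxy-3-phenylpropanoic acid. Ring C is the only ring formed; rings A and B are bought as arenes.
3. The feature the strategy rests on: ring A carries oxygen at C5, C7 and C8a, so as an open 3,5-bis(benzyloxy)phenyl ether it has a mirror plane through C8a and C6. The two carbons ortho to O1 are therefore interchangeable (either one becomes C4a), and the para carbon (future C6) cannot reach the tethered acyl group.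
4. C2–C3–C4 map onto C3–C2–C1 of trans-(2R,3S)-3-phenylglycidate. O1–C2 is made by phenoxide opening at the benzylic carbon with inversion, the C3 oxygen is the former epoxide oxygen (retention), and C4 is the glycidate carboxyl carbon.
5. The carboxyl group is carried as an allyl ester so that the (S)-2-methylbutanoate can be installed before ring closure and the acid then released without hydroxide.

Key step: step 6

Assumption: methyl (2R,3S)-3-phenylglycidate, 3,5-bis(benzyloxy)phenol and (S)-2-methylbutanoic acid are bought as single, defined compounds; ring positions are given in flavanone numbering (O1, C2, C3, C4, C4a, C5–C8, C8a).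

**Route**

Step 1
Reactants: 1 methyl (2R,3S)-3-phenyloxirane-2-carboxylate
Product: 2 potassium (2R,3S)-3-phenyloxirane-2-carboxylate
Conditions: KOH (1.0 equiv), EtOH, 0 °C; salt collected by filtration and dried
Reagents that add atoms: potassium hydroxide, [K+].[OH-]
Why: Saponification (acyl-oxygen ester hydrolysis) of a glycidic ester to its stable potassium salt should leave the epoxide and both stereocentres untouched, because the labile free glycidic acid is never generated.

Step 2
Reactants: 2 potassium (2R,3S)-3-phenyloxirane-2-carboxylate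
Product: 3 prop-2-en-1-yl (2R,3S)-3-phenyloxirane-2-carboxylate
Conditions: allyl bromide (1.2 equiv), DMF, rt
Reagents that add atoms: allyl bromide, C=CCBr
Why: SN2 O-alkylation of a carboxylate salt in a dipolar aprotic solvent gives an ester that can later be removed without hydroxide or hydrogen, and no stereocentre takes part.

Step 3
Reactants: 3 prop-2-en-1-yl (2R,3S)-3-phenyloxirane-2-carboxylate; 4 3,5-bis(benzyloxy)phenol
Product: 5 prop-2-en-1-yl (2R,3R)-3-[3,5-bis(benzyloxy)phenoxy]-2-hydroxy-3-phenylpropanoate
Conditions: 4 (1.2 equiv), Cs2CO3 (0.2 equiv), dry DMF, 50 °C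
Reagents that add atoms: none
Why: Base-catalysed SN2 epoxide opening of a 3-arylglycidate by a phenoxide should occur at the benzylic carbon β to the ester, anti to the departing oxygen, so C3 is inverted (S to R) while C2 keeps its oxygen and its R configuration.

Step 4
Reactants: 5 prop-2-en-1-yl (2R,3R)-3-[3,5-bis(benzyloxy)phenoxy]-2-hydroxy-3-phenylpropanoate; 6 (2S)-2-methylbutanoic acid
Product: 7 prop-2-en-1-yl (2R,3R)-3-[3,5-bis(benzyloxy)phenoxy]-2-{[(2S)-2-methylbutanoyl]oxy}-3-phenylpropanoate
Conditions: 6 (1.5 equiv), DCC (1.5 equiv), DMAP (0.1 equiv), CH2Cl2, 0 °C to rt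
Reagents that add atoms: none
Why: Steglich esterification of the only free hydroxyl, with DMAP kept catalytic and no further amine base, should retain both the α-stereocentre of the acid and C2 of the alcohol.

Step 5
Reactants: 7 prop-2-en-1-yl (2R,3R)-3-[3,5-bis(benzyloxy)phenoxy]-2-{[(2S)-2-methylbutanoyl]oxy}-3-phenylpropanoate
Product: 8 (2R,3R)-3-[3,5-bis(benzyloxy)phenoxy]-2-{[(2S)-2-methylbutanoyl]oxy}-3-phenylpropanoic acid
Conditions: Pd(PPh3)4 (5 mol%), morpholine (5 equiv), THF, rt; then dilute aq. KHSO4
Reagents that add atoms: none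
Why: Tsuji–Trost deallylation: Pd(0) ionises the allyl ester to a π-allyl complex that morpholine captures, so the acid is released without hydroxide and the 2-methylbutanoate, the benzyl ethers and both stereocentres should remain.

Step 6
Reactants: 8 (2R,3R)-3-[3,5-bis(benzyloxy)phenoxy]-2-{[(2S)-2-methylbutanoyl]oxy}-3-phenylpropanoic acid
Product: 10 (2R,3R)-5,7-bis(benzyloxy)-4-oxo-2-phenylchroman-3-yl (2S)-2-methylbutanoate, via acyl trifluoroacetate 9 (not isolated)
Conditions: TFAA (1.5 equiv), CH2Cl2 (0.02 M), 0 °C to rt; aq. NaHCO3 work-up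
Reagents that add atoms: trifluoroacetic anhydride, O=C(OC(=O)C(F)(F)F)C(F)(F)F (its atoms stay in 9 only, none in 10)
Why: Trifluoroacetic anhydride converts the carboxylic acid into acyl trifluoroacetate 9, whose acid-activated, acylium-like carbonyl carbon is attacked by the arene carbon ortho to the ether oxygen, and the Wheland intermediate loses its proton to trifluoroacetate, forming C4–C4a. The closest known reaction type is the anhydride-mediated intramolecular Friedel–Crafts acylation of 3-aryloxypropanoic acids to chroman-4-ones, including 3-aryloxy-3-phenylpropanoic acids that give flavanones. The pyranone ring closes in a 6-exo-trig mode at the acyl carbon, the carbonyl oxygen staying outside the new ring. No stereocentre is created: C2 and C3 come unchanged from 8, no base is present so no ketene can form at C3, and the 2,3-trans arrangement is also the thermodynamically preferred one should any acid enolisation occur. The step needs regio- and chemoselectivity: the two carbons ortho to O1 are equivalent by the mirror symmetry of the 3,5-bis(benzyloxy)phenyl ether and each is activated by three oxygen donors (two ortho, one para), while the para carbon cannot reach the acyl group, so only one chromanone can form. The triply activated ring should react without a strong Lewis acid, which keeps the benzyl ethers and the benzylic C2–O1 bond intact, and high dilution with only a slight excess of anhydride favours ring closure over intermolecular acylation or trifluoroacetylation.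

Step 7
Reactants: 10 (2R,3R)-5,7-bis(benzyloxy)-4-oxo-2-phenylchroman-3-yl (2S)-2-methylbutanoate
Product: 11 (2R,3R)-5,7-dihydroxy-4-oxo-2-phenylchroman-3-yl (2S)-2-methylbutanoate
Conditions: H2 (1 atm), 10% Pd/C, EtOAc, rt; stopped after uptake of 2 equiv H2
Reagents that add atoms: none
Why: Catalytic hydrogenolysis of the two aryl benzyl ethers under neutral conditions should spare the ester, the aryl ketone and the two ring stereocentres and give the target.

**Compound list**

1 | methyl (2R,3S)-3-phenyloxirane-2-carboxylate (methyl trans-3-phenylglycidate) | COC(=O)[C@@H]1O[C@H]1c1ccccc1 | starting material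
2 | potassium (2R,3S)-3-phenyloxirane-2-carboxylate | O=C([O-])[C@@H]1O[C@H]1c1ccccc1.[K+] | intermediate
3 | prop-2-en-1-yl (2R,3S)-3-phenyloxirane-2-carboxylate | C=CCOC(=O)[C@@H]1O[C@H]1c1ccccc1 | intermediate
4 | 3,5-bis(benzyloxy)phenol | Oc1cc(OCc2ccccc2)cc(OCc2ccccc2)c1 | starting material
5 | prop-2-en-1-yl (2R,3R)-3-[3,5-bis(benzyloxy)phenoxy]-2-hydroxy-3-phenylpropanoate | O[C@@H](C(=O)OCC=C)[C@H](Oc1cc(OCc2ccccc2)cc(OCc2ccccc2)c1)c1ccccc1 | intermediate
6 | (2S)-2-methylbutanoic acid | CC[C@H](C)C(=O)O | starting material
7 | prop-2-en-1-yl (2R,3R)-3-[3,5-bis(benzyloxy)phenoxy]-2-{[(2S)-2-methylbutanoyl]oxy}-3-phenylpropanoate | CC[C@H](C)C(=O)O[C@@H](C(=O)OCC=C)[C@H](Oc1cc(OCc2ccccc2)cc(OCc2ccccc2)c1)c1ccccc1 | intermediate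
8 | (2R,3R)-3-[3,5-bis(benzyloxy)phenoxy]-2-{[(2S)-2-methylbutanoyl]oxy}-3-phenylpropanoic acid | CC[C@H](C)C(=O)O[C@@H](C(=O)O)[C@H](Oc1cc(OCc2ccccc2)cc(OCc2ccccc2)c1)c1ccccc1 | intermediate
9 | (2R,3R)-3-[3,5-bis(benzyloxy)phenoxy]-2-{[(2S)-2-methylbutanoyl]oxy}-3-phenylpropanoic trifluoroacetic anhydride | CC[C@H](C)C(=O)O[C@@H](C(=O)OC(=O)C(F)(F)F)[C@H](Oc1cc(OCc2ccccc2)cc(OCc2ccccc2)c1)c1ccccc1 | intermediate (not isolated)
10 | (2R,3R)-5,7-bis(benzyloxy)-4-oxo-2-phenylchroman-3-yl (2S)-2-methylbutanoate | CC[C@H](C)C(=O)O[C@H]1C(=O)c2c(OCc3ccccc3)cc(OCc3ccccc3)cc2O[C@@H]1c1ccccc1 | intermediate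
11 | (2R,3R)-5,7-dihydroxy-4-oxo-2-phenylchroman-3-yl (2S)-2-methylbutanoate | CC[C@H](C)C(=O)O[C@H]1C(=O)c2c(O)cc(O)cc2O[C@@H]1c1ccccc1 | target

**Step count**

Total step count: 7. Longest linear sequence: 7 steps (1 to 11); 4 and 6 enter as purchased building blocks.

**Steps most likely to fail**

Step 6 (ring closure). Three processes could compete with the closure:
- trifluoroacetylation or intermolecular acylation of the very electron-rich ring;
- capture of the activated carboxyl carbon by the neighbouring 2-methylbutanoyloxy carbonyl, leading to acyl scrambling or epimerisation at the carbon that becomes C3;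
- acid-induced ionisation of the benzylic C–OAr bond with loss of the phenol.

The fallback sets out from 5 and comes back at 10; it closes the ring before the side-chain ester is installed. Compound 5 is deallylated with Pd(PPh3)4/morpholine in THF to (2R,3R)-3-[3,5-bis(benzyloxy)phenoxy]-2-hydroxy-3-phenylpropanoic acid F1. An excess of trifluoroacetic anhydride in CH2Cl2 at 0 °C turns F1 into (2R,3R)-3-[3,5-bis(benzyloxy)phenoxy]-3-phenyl-2-(trifluoroacetoxy)propanoic trifluoroacetic anhydride F2. Its trifluoroacetoxy neighbour is non-participating and retards benzylic ionisation, and F2 should cyclise to (2R,3R)-5,7-bis(benzyloxy)-4-oxo-2-phenylchroman-3-yl trifluoroacetate F3. Methanol with NaHCO3 during work-up removes the labile trifluoroacetate and gives (2R,3R)-5,7-bis(benzyloxy)-3-hydroxy-2-phenylchroman-4-one F4. Steglich esterification of F4 with 6 (DCC, catalytic DMAP, CH2Cl2, 0 °C) gives 10; with both phenols benzylated the 3-hydroxyl is the only acylation site.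

Step 3 (epoxide opening). The phenoxide may attack the ester carbonyl or the α-carbon instead of the benzylic carbon. The ambident 3,5-dialkoxyphenoxide may alkylate through carbon. Partial ionisation at the benzylic carbon may erode the inversion.

The fallback sets out from 4 and comes back at 5; it moves the three-carbon unit to the alcohol oxidation level, where benzylic opening by phenoxides is well established. Compound 4 and commercial (2S,3S)-3-phenyloxiran-2-ylmethanol F5 are heated in aqueous NaOH at 70 °C to give (2S,3R)-3-[3,5-bis(benzyloxy)phenoxy]-3-phenylpropane-1,2-diol F6 by attack at the benzylic carbon with inversion. TEMPO (catalytic) with PhI(OAc)2 in MeCN–water oxidises the primary alcohol selectively to the carboxylic acid, giving the hydroxy acid F1 already described above. Allyl bromide with KHCO3 in DMF then gives 5.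

Step 7 (hydrogenolysis). Debenzylation may be accompanied by hydrogenolysis of the benzylic C2–O1 bond or by reduction of the C4 carbonyl if the catalyst stays active after the benzyl groups are gone.

The fallback sets out from 10 and comes back at 11; it replaces reductive cleavage by Lewis-acid dealkylation. BCl3 with pentamethylbenzene as cation scavenger in CH2Cl2 at −78 °C should remove both aryl benzyl ethers while leaving the ester, the ketone and the heterocycle untouched. No new compound is made.

**Further compounds**

F1 | step 6 | (2R,3R)-3-[3,5-bis(benzyloxy)phenoxy]-2-hydroxy-3-phenylpropanoic acid | O[C@@H](C(=O)O)[C@H](Oc1cc(OCc2ccccc2)cc(OCc2ccccc2)c1)c1ccccc1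
F2 | step 6 | (2R,3R)-3-[3,5-bis(benzyloxy)phenoxy]-3-phenyl-2-(trifluoroacetoxy)propanoic trifluoroacetic anhydride | FC(F)(F)C(=O)O[C@@H](C(=O)OC(=O)C(F)(F)F)[C@H](Oc1cc(OCc2ccccc2)cc(OCc2ccccc2)c1)c1ccccc1
F3 | step 6 | (2R,3R)-5,7-bis(benzyloxy)-4-oxo-2-phenylchroman-3-yl trifluoroacetate | FC(F)(F)C(=O)O[C@H]1C(=O)c2c(OCc3ccccc3)cc(OCc3ccccc3)cc2O[C@@H]1c1ccccc1
F4 | step 6 | (2R,3R)-5,7-bis(benzyloxy)-3-hydroxy-2-phenylchroman-4-one | O[C@H]1C(=O)c2c(OCc3ccccc3)cc(OCc3ccccc3)cc2O[C@@H]1c1ccccc1
F5 | step 3 | (2S,3S)-3-phenyloxiran-2-ylmethanol | OC[C@@H]1O[C@H]1c1ccccc1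
F6 | step 3 | (2S,3R)-3-[3,5-bis(benzyloxy)phenoxy]-3-phenylpropane-1,2-diol | OC[C@H](O)[C@H](Oc1cc(OCc2ccccc2)cc(OCc2ccccc2)c1)c1ccccc1
F0 | step 7 | none | none
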